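**Retrosynthetic overview**
1. Target 15 comes from 14 and 13 by hydrogenolysis of the C5/C6 benzyl ethers and methanolysis of the C3'/C5' acetates.
2. 13 comes from diketone 12 by cutting O1–C8a. C8a is the single C–H carbon of the tetraoxygenated ring A (ortho to the C8 methoxy, para to the C6 oxygen), so O1 is supplied by the carbonyl/enol oxygen on C2 and bonded to C8a by anodic C–H oxygenation; ring A then needs four oxygens, not five.
3. 12 comes from ring A ketone 8 and ring B acid chloride 11 by forming the C2–C3 bond (Claisen-type acylation under soft enolisation).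
4. 8 comes from 2,3-dihydroxy-4-methoxybenzaldehyde 1 (C5 bromination, methoxylation, benzylation, methoxymethyl Grignard from 5, oxidation); 11 comes from 3,5-dihydroxy-4-methoxybenzoic acid 9.
5. Ring order: rings A and B are bought as benzenes; ring C is the only ring made, and it is closed last, in step 9.

Key step: step 9

Remark: diketone 12 is drawn in its keto form; it is racemic at the central carbon and in equilibrium with its enols, and that carbon becomes sp2 in step 9, so the target has no stereocentre to control. Flavone numbering is used for positions in 12–15.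

**Step 1**
Reactants: 1 2,3-dihydroxy-4-methoxybenzaldehyde
Product: 2 5-bromo-2,3-dihydroxy-4-methoxybenzaldehyde
Conditions: Br2 (1.0 equiv), AcOH, 15 °C → rt
Reagents that add atoms: bromine, BrBr
Why: Electrophilic aromatic bromination should go to C5, which is para to the C2 hydroxyl, ortho to the C4 methoxy and meta to the formyl group, whereas C6 is ortho to the deactivating formyl group.

**Step 2**
Reactants: 2 5-bromo-2,3-dihydroxy-4-methoxybenzaldehyde
Product: 3 2,3-dihydroxy-4,5-dimethoxybenzaldehyde
Conditions: NaOMe (5 equiv), CuBr (0.2 equiv), MeOH/DMF, 110 °C, N2; then aq HCl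
Reagents that add atoms: sodium methoxide, C[O-].[Na+]
Why: Copper-catalysed Ullmann-type methoxylation of an aryl bromide, the reaction type that converts 5-bromovanillin into syringaldehyde; the catecholate formed first shields the aldehyde from alkoxide addition.

**Step 3**
Reactants: 3 2,3-dihydroxy-4,5-dimethoxybenzaldehyde
Product: 4 2,3-bis(benzyloxy)-4,5-dimethoxybenzaldehyde
Conditions: BnBr (2.4 equiv), K2CO3 (3 equiv), DMF, 60 °C, N2
Reagents that add atoms: benzyl bromide, BrCc1ccccc1
Why: Williamson etherification of both phenoxides, including the hydrogen-bonded C2 hydroxyl, in a dipolar aprotic solvent; the non-enolisable aldehyde is inert.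

**Step 4**
Reactants: 4 2,3-bis(benzyloxy)-4,5-dimethoxybenzaldehyde; 5 chloromethyl methyl ether
Product: 7 rac-1-[2,3-bis(benzyloxy)-4,5-dimethoxyphenyl]-2-methoxyethan-1-ol, via methoxymethylmagnesium chloride 6 (not isolated)
Conditions: 5 (2.5 equiv), Mg turnings, HgCl2 (cat.), THF, −25 °C; then 4, −25 → 0 °C; aq NH4Cl
Reagents that add atoms: none
Why: Grignard addition of the α-alkoxy organomagnesium reagent, made and used cold to avoid its α-elimination, to an aldehyde without acidic hydrogens; the carbinol centre forms as the racemate and is removed in step 5.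

**Step 5**
Reactants: 7 rac-1-[2,3-bis(benzyloxy)-4,5-dimethoxyphenyl]-2-methoxyethan-1-ol
Product: 8 1-[2,3-bis(benzyloxy)-4,5-dimethoxyphenyl]-2-methoxyethan-1-one
Conditions: DMP (1.3 equiv), CH2Cl2, rt
Reagents that add atoms: none
Why: Dess–Martin oxidation of a secondary benzylic alcohol under neutral conditions that leave the benzyl and methyl ethers untouched.

**Step 6**
Reactants: 9 3,5-dihydroxy-4-methoxybenzoic acid
Product: 10 3,5-diacetoxy-4-methoxybenzoic acid
Conditions: Ac2O (3.5 equiv), aq NaOH, 0 °C; then HCl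
Reagents that add atoms: acetic anhydride, CC(=O)OC(C)=O
Why: Schotten–Baumann-type O-acetylation of the two phenoxides in cold aqueous alkali, in which the carboxylate stays free and is recovered as the acid on acidification.

**Step 7**
Reactants: 10 3,5-diacetoxy-4-methoxybenzoic acid
Product: 11 3,5-diacetoxy-4-methoxybenzoyl chloride
Conditions: (COCl)2 (1.3 equiv), DMF (cat.), CH2Cl2, 0 °C → rt
Reagents that add atoms: oxalyl chloride, O=C(Cl)C(=O)Cl
Why: Acid chloride formation through the Vilsmeier-type chloroiminium catalyst at room temperature, conditions to which aryl acetates are inert.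

**Step 8**
Reactants: 8 1-[2,3-bis(benzyloxy)-4,5-dimethoxyphenyl]-2-methoxyethan-1-one; 11 3,5-diacetoxy-4-methoxybenzoyl chloride
Product: 12 rac-1-[2,3-bis(benzyloxy)-4,5-dimethoxyphenyl]-3-(3,5-diacetoxy-4-methoxyphenyl)-2-methoxypropane-1,3-dione
Conditions: MgBr2·OEt2 (2.5 equiv), i-Pr2NEt (3 equiv), 11 (1.1 equiv), CH2Cl2, 0 °C → rt; then 1 M HCl
Reagents that add atoms: none
Why: Claisen-type C-acylation under soft enolisation, in which magnesium chelated between the carbonyl and the α-methoxy oxygen makes the CH2 acidic enough for i-Pr2NEt and the enolate reacts at carbon with the acid chloride far faster than with the aryl acetates; the new centre between the carbonyls is racemic and enolisable.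

**Step 9**
Reactants: 12 rac-1-[2,3-bis(benzyloxy)-4,5-dimethoxyphenyl]-3-(3,5-diacetoxy-4-methoxyphenyl)-2-methoxypropane-1,3-dione
Product: 13 5,6-bis(benzyloxy)-2-(3,5-diacetoxy-4-methoxyphenyl)-3,7,8-trimethoxy-4H-chromen-4-one
Conditions: undivided cell, graphite anode, Pt cathode, constant current (ca. 3 mA cm−2, 2.2 F mol−1), Bu4NPF6 (0.1 M), 1,1,1,3,3,3-hexafluoropropan-2-ol (HFIP)/CH2Cl2 4:1, rt
Reagents that add atoms: none
Why: Proposed new method: anodic oxidation in HFIP should remove one electron from ring A of 12, its only electron-rich arene, and the carbonyl or enol oxygen on the carbon bearing ring B then attacks C8a of the radical cation, after which loss of the C3 proton, a second electron and the C8a proton gives the aromatic chromone while protons are reduced to H2 at the cathode. The closest known reaction types are the anodic dehydrogenative C–O cyclisations of biaryl-2-carboxylic acids to benzocoumarins and of N-aryl amides to benzoxazoles, and the CuI-mediated O-arylation of 1-(2-haloaryl)-1,3-diketones to flavones; an anodic C–H/O–H closure of a 1,3-diketone onto an arene C–H has not been shown. Ring C closes in a six-membered 6-endo mode, the oxygen adding to one end of the C4a–C8a arene bond, which stays inside the new ring. No stereocentre is formed, and the racemic central carbon of the diketone becomes sp2 C3. The step needs ring A to be oxidised before ring B and the oxygen to bond at C8a: the two acetates raise the potential of ring B so that the other carbonyl oxygen cannot close onto C2' or C6', and C8a is the only ring A carbon bearing hydrogen, ortho to the C8 methoxy and para to the C6 ether, so only attack there can be made permanent by proton loss. HFIP is non-nucleophilic and stabilises the radical cation, and the charge is held near 2 F per mole to spare the product and the benzyl ethers.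

**Step 10**
Reactants: 13 5,6-bis(benzyloxy)-2-(3,5-diacetoxy-4-methoxyphenyl)-3,7,8-trimethoxy-4H-chromen-4-one
Product: 14 5,6-bis(benzyloxy)-2-(3,5-dihydroxy-4-methoxyphenyl)-3,7,8-trimethoxy-4H-chromen-4-one
Conditions: K2CO3 (2.5 equiv), MeOH/THF, 0 °C → rt; then 1 M HCl to pH 5
Reagents that add atoms: none
Why: Base-mediated transesterification (methanolysis) of the two aryl acetates, the most electrophilic groups in 13, under conditions to which the benzyl ethers, methyl ethers and chromone are stable.

**Step 11**
Reactants: 14 5,6-bis(benzyloxy)-2-(3,5-dihydroxy-4-methoxyphenyl)-3,7,8-trimethoxy-4H-chromen-4-one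
Product: 15 5,6,3',5'-tetrahydroxy-3,7,8,4'-tetramethoxyflavone
Conditions: H2 (1 atm), Pd/C (10 wt %), EtOAc/MeOH, rt; filtration under N2
Reagents that add atoms: none
Why: Catalytic hydrogenolysis of the two aryl benzyl ethers under neutral conditions, which should leave the tetrasubstituted C2=C3 bond of the chromone and the methyl ethers untouched and releases the air-sensitive 5,6-diol only at the end.

**Compound list**
1 | 2,3-dihydroxy-4-methoxybenzaldehyde | COc1ccc(C=O)c(O)c1O | starting material
2 | 5-bromo-2,3-dihydroxy-4-methoxybenzaldehyde | COc1c(Br)cc(C=O)c(O)c1O | intermediate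
3 | 2,3-dihydroxy-4,5-dimethoxybenzaldehyde | COc1cc(C=O)c(O)c(O)c1OC | intermediate
4 | 2,3-bis(benzyloxy)-4,5-dimethoxybenzaldehyde | COc1cc(C=O)c(OCc2ccccc2)c(OCc2ccccc2)c1OC | intermediate
5 | chloromethyl methyl ether | COCCl | starting material
6 | methoxymethylmagnesium chloride | COC[Mg]Cl | intermediate (not isolated)
7 | rac-1-[2,3-bis(benzyloxy)-4,5-dimethoxyphenyl]-2-methoxyethan-1-ol | COCC(O)c1cc(OC)c(OC)c(OCc2ccccc2)c1OCc1ccccc1 | intermediate
8 | 1-[2,3-bis(benzyloxy)-4,5-dimethoxyphenyl]-2-methoxyethan-1-one | COCC(=O)c1cc(OC)c(OC)c(OCc2ccccc2)c1OCc1ccccc1 | intermediate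
9 | 3,5-dihydroxy-4-methoxybenzoic acid | COc1c(O)cc(C(=O)O)cc1O | starting material
10 | 3,5-diacetoxy-4-methoxybenzoic acid | COc1c(OC(C)=O)cc(C(=O)O)cc1OC(C)=O | intermediate
11 | 3,5-diacetoxy-4-methoxybenzoyl chloride | COc1c(OC(C)=O)cc(C(=O)Cl)cc1OC(C)=O | intermediate
12 | rac-1-[2,3-bis(benzyloxy)-4,5-dimethoxyphenyl]-3-(3,5-diacetoxy-4-methoxyphenyl)-2-methoxypropane-1,3-dione (keto form, enolisable) | COC(C(=O)c1cc(OC)c(OC)c(OCc2ccccc2)c1OCc1ccccc1)C(=O)c1cc(OC(C)=O)c(OC)c(OC(C)=O)c1 | intermediate
13 | 5,6-bis(benzyloxy)-2-(3,5-diacetoxy-4-methoxyphenyl)-3,7,8-trimethoxy-4H-chromen-4-one | CC(=O)Oc1cc(-c2oc3c(OC)c(OC)c(OCc4ccccc4)c(OCc4ccccc4)c3c(=O)c2OC)cc(OC(C)=O)c1OC | intermediate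
14 | 5,6-bis(benzyloxy)-2-(3,5-dihydroxy-4-methoxyphenyl)-3,7,8-trimethoxy-4H-chromen-4-one | COc1c(O)cc(-c2oc3c(OC)c(OC)c(OCc4ccccc4)c(OCc4ccccc4)c3c(=O)c2OC)cc1O | intermediate
15 | 5,6,3',5'-tetrahydroxy-3,7,8,4'-tetramethoxyflavone | COc1c(O)cc(-c2oc3c(OC)c(OC)c(O)c(O)c3c(=O)c2OC)cc1O | target

**Step count**
Total steps: 11. Longest linear sequence: 9 steps (steps 1, 2, 3, 4, 5, 8, 9, 10, 11); the ring B branch (steps 6, 7) joins at step 8.

**Steps most likely to fail**

1. Step 9 (proposed new method). The radical cation may follow other paths than closure at C8a: anodic loss of a benzyl group from ring A with onward oxidation to a quinone, oxidation of the enol at C3 with capture by solvent, ipso attack at the benzyloxy-bearing carbon, or further oxidation of the product. Fallback with known chemistry, setting out from 4 and returning at 13: the O1–C8a bond is made by copper-mediated O-arylation of an aryl bromide instead of C–H oxidation. Aldehyde 4 is brominated at its only ring C–H (NBS, DMF, rt) to give 2,3-bis(benzyloxy)-6-bromo-4,5-dimethoxybenzaldehyde F1. Addition of 6 as in step 4 should give rac-1-[2,3-bis(benzyloxy)-6-bromo-4,5-dimethoxyphenyl]-2-methoxyethan-1-ol F2, and DMP oxidation 1-[2,3-bis(benzyloxy)-6-bromo-4,5-dimethoxyphenyl]-2-methoxyethan-1-one F3. Acylation with 11 under the conditions of step 8 should give rac-1-[2,3-bis(benzyloxy)-6-bromo-4,5-dimethoxyphenyl]-3-(3,5-diacetoxy-4-methoxyphenyl)-2-methoxypropane-1,3-dione F4. CuI (10 mol %), K2CO3, DMF, 90 °C then closes ring C by intramolecular Ullmann-type O-arylation of the enolate and rejoins the route at 13. Any acetate lost in this basic step is of no consequence, since step 10 removes both.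

2. Step 2. Under hot alkoxide the bromide may be lost reductively, and the copper-bound catecholate may be oxidised or may stall the catalyst by chelation. Fallback setting out from 2 and returning at 4: the oxygen is introduced through boron on the protected catechol. Benzylation of 2 (BnBr, K2CO3, DMF) should give 2,3-bis(benzyloxy)-5-bromo-4-methoxybenzaldehyde F5. Miyaura borylation (B2pin2, Pd(dppf)Cl2, KOAc, dioxane, 90 °C) should give 2,3-bis(benzyloxy)-4-methoxy-5-(4,4,5,5-tetramethyl-1,3,2-dioxaborolan-2-yl)benzaldehyde F6. Oxidation of the C–B bond with N-methylmorpholine N-oxide (THF, 50 °C), which spares the aldehyde, should give 2,3-bis(benzyloxy)-5-hydroxy-4-methoxybenzaldehyde F7, and methylation (MeI, K2CO3, DMF) gives 4.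

3. Step 8. The magnesium enolate may be acylated on oxygen, the product may be acylated a second time, or MgBr2 may cleave the benzyl ether ortho to the carbonyl by chelation. Fallback setting out from 11 and 8 and returning at 12: the C2–C3 bond is made by aldol addition and the diketone by oxidation. Rosenmund reduction of 11 (H2, Pd/BaSO4, 2,6-lutidine, THF) should give 3,5-diacetoxy-4-methoxybenzaldehyde F8. The lithium enolate of 8 (LiN(SiMe3)2, 1.0 equiv, THF, −78 °C) is added to F8 and quenched cold with AcOH to give 1-[2,3-bis(benzyloxy)-4,5-dimethoxyphenyl]-3-(3,5-diacetoxy-4-methoxyphenyl)-3-hydroxy-2-methoxypropan-1-one F9 as a mixture of racemic diastereomers. DMP oxidation of the carbinol then gives 12.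

**Further compounds**
F1 | step 9 | 2,3-bis(benzyloxy)-6-bromo-4,5-dimethoxybenzaldehyde | COc1c(Br)c(C=O)c(OCc2ccccc2)c(OCc2ccccc2)c1OC
F2 | step 9 | rac-1-[2,3-bis(benzyloxy)-6-bromo-4,5-dimethoxyphenyl]-2-methoxyethan-1-ol | COCC(O)c1c(Br)c(OC)c(OC)c(OCc2ccccc2)c1OCc1ccccc1
F3 | step 9 | 1-[2,3-bis(benzyloxy)-6-bromo-4,5-dimethoxyphenyl]-2-methoxyethan-1-one | COCC(=O)c1c(Br)c(OC)c(OC)c(OCc2ccccc2)c1OCc1ccccc1
F4 | step 9 | rac-1-[2,3-bis(benzyloxy)-6-bromo-4,5-dimethoxyphenyl]-3-(3,5-diacetoxy-4-methoxyphenyl)-2-methoxypropane-1,3-dione | COC(C(=O)c1c(Br)c(OC)c(OC)c(OCc2ccccc2)c1OCc1ccccc1)C(=O)c1cc(OC(C)=O)c(OC)c(OC(C)=O)c1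
F5 | step 2 | 2,3-bis(benzyloxy)-5-bromo-4-methoxybenzaldehyde | COc1c(Br)cc(C=O)c(OCc2ccccc2)c1OCc1ccccc1
F6 | step 2 | 2,3-bis(benzyloxy)-4-methoxy-5-(4,4,5,5-tetramethyl-1,3,2-dioxaborolan-2-yl)benzaldehyde | COc1c(B2OC(C)(C)C(C)(C)O2)cc(C=O)c(OCc2ccccc2)c1OCc1ccccc1
F7 | step 2 | 2,3-bis(benzyloxy)-5-hydroxy-4-methoxybenzaldehyde | COc1c(O)cc(C=O)c(OCc2ccccc2)c1OCc1ccccc1
F8 | step 8 | 3,5-diacetoxy-4-methoxybenzaldehyde | COc1c(OC(C)=O)cc(C=O)cc1OC(C)=O
F9 | step 8 | 1-[2,3-bis(benzyloxy)-4,5-dimethoxyphenyl]-3-(3,5-diacetoxy-4-methoxyphenyl)-3-hydroxy-2-methoxypropan-1-one (racemic diastereomer mixture) | COC(C(=O)c1cc(OC)c(OC)c(OCc2ccccc2)c1OCc1ccccc1)C(O)c1cc(OC(C)=O)c(OC)c(OC(C)=O)c1
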